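**Strategy**

Everything rests on cutting the bond between the quaternary ring carbon C2 of the dihydrofuranone (numbering: O1, C2 with CO2Me, C3 aryl, C4 enol oxygen, C5 lactone C=O) and the benzylic CH2 of the epoxyprenyl phenol ring. Because C2 carries the ester and is tied through C3=C4 to C5=O, its C–H form ionises to a flat aromatic 2-oxidofuran. A chiral ammonium phase-transfer catalyst guides a 4-siloxybenzyl bromide, already bearing the Shi-derived (R)-epoxide, onto one face of that anion: both halves are joined and the quaternary stereocentre is created in one operation. The precursor is a racemic, bis-TIPS-protected 2-H furanone made by pyruvate–glyoxylate aldol lactonisation.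

Key step: step 9

Assumption: the sense of induction of the N-spiro ammonium catalyst on this anion cannot be read from a simple model; the two antipodes are equally available, and whichever proves to deliver the drawn C2 configuration would be used.

**Route**

Step 1
Reactants: 1 4-hydroxyphenylpyruvic acid
Product: 2 methyl 3-(4-hydroxyphenyl)-2-oxopropanoate
Conditions: MeOH, cat. H2SO4, rt to 40 °C
Reagents that add atoms: methanol, CO
Why: Fischer esterification of the α-keto acid leaves the phenol untouched and should give the ester as a keto/enol mixture.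

Step 2
Reactants: 2 methyl 3-(4-hydroxyphenyl)-2-oxopropanoate; 3 methyl glyoxylate
Product: 5 methyl 4-hydroxy-3-(4-hydroxyphenyl)-5-oxo-2,5-dihydrofuran-2-carboxylate (racemic), via aldol adduct 4 (not isolated)
Conditions: 3 (1.5 equiv, freshly distilled), Et3N (1.2 equiv), THF, 0 °C to rt; then 1 M HCl
Reagents that add atoms: none
Why: Cross-aldol addition of the pyruvate enolate to the far more electrophilic glyoxylate aldehyde, then lactonisation of the new hydroxyl onto the activated α-keto ester and enolisation (isotetronic acid synthesis); the C2–H centre is racemic and is erased in step 9.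

Step 3
Reactants: 5 methyl 4-hydroxy-3-(4-hydroxyphenyl)-5-oxo-2,5-dihydrofuran-2-carboxylate
Product: 6 methyl 5-oxo-4-[(triisopropylsilyl)oxy]-3-{4-[(triisopropylsilyl)oxy]phenyl}-2,5-dihydrofuran-2-carboxylate (racemic)
Conditions: TIPSCl (2.5 equiv), imidazole (5 equiv), DMF, rt
Reagents that add atoms: triisopropylsilyl chloride, CC(C)[Si](Cl)(C(C)C)C(C)C
Why: O-silylation of the phenol and of the phenol-like enol hydroxyl; TIPSCl/imidazole is too weak a system to silylate the acidic C2–H position.

Step 4
Reactants: 7 3-bromo-4-hydroxybenzaldehyde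
Product: 8 3-bromo-4-[(triisopropylsilyl)oxy]benzaldehyde
Conditions: TIPSCl (1.2 equiv), imidazole (2.5 equiv), DMF, rt
Reagents that add atoms: triisopropylsilyl chloride, CC(C)[Si](Cl)(C(C)C)C(C)C
Why: Phenol silylation to a robust TIPS ether that blocks the phenoxide in all later steps.

Step 5
Reactants: 8 3-bromo-4-[(triisopropylsilyl)oxy]benzaldehyde; 9 tributyl(3-methylbut-2-en-1-yl)stannane
Product: 10 3-(3-methylbut-2-en-1-yl)-4-[(triisopropylsilyl)oxy]benzaldehyde
Conditions: 9 (1.3 equiv), Pd(PPh3)4 (5 mol %), DMF (degassed), 90 °C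
Reagents that add atoms: none
Why: Stille coupling: oxidative addition into the C–Br bond, transfer of the prenyl group through its CH2 terminus and reductive elimination should give the linear prenyl arene under base- and fluoride-free conditions that spare the aryl silyl ether.

Step 6
Reactants: 10 3-(3-methylbut-2-en-1-yl)-4-[(triisopropylsilyl)oxy]benzaldehyde
Product: 11 {3-(3-methylbut-2-en-1-yl)-4-[(triisopropylsilyl)oxy]phenyl}methanol
Conditions: NaBH4, THF–MeOH, 0 °C
Reagents that add atoms: none
Why: Borohydride reduction of the aldehyde; alkene and silyl ether are inert, and the silyl ether is no longer activated once the formyl group is gone.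

Step 7
Reactants: 11 {3-(3-methylbut-2-en-1-yl)-4-[(triisopropylsilyl)oxy]phenyl}methanol
Product: 12 (3-{[(2R)-3,3-dimethyloxiran-2-yl]methyl}-4-[(triisopropylsilyl)oxy]phenyl)methanol
Conditions: D-fructose-derived Shi ketone (0.3 equiv), Oxone (1.4 equiv), K2CO3, cat. Bu4NHSO4, MeCN–DMM / aq. Na2B4O7–EDTA buffer (pH about 10.5), 0 °C
Reagents that add atoms: Oxone (potassium peroxymonosulfate), [K+].[O-]S(=O)(=O)OO
Why: Shi asymmetric epoxidation: the chiral dioxirane transfers oxygen through a spiro transition state to one face of the only alkene, and the D-fructose-derived ketone should give the (R)-epoxide, the sense established for trans-disubstituted and trisubstituted (including 2-methylalk-2-ene) substrates.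

Step 8
Reactants: 12 (3-{[(2R)-3,3-dimethyloxiran-2-yl]methyl}-4-[(triisopropylsilyl)oxy]phenyl)methanol
Product: 13 {4-(bromomethyl)-2-{[(2R)-3,3-dimethyloxiran-2-yl]methyl}phenoxy}tri(propan-2-yl)silane
Conditions: CBr4 (1.3 equiv), PPh3 (1.3 equiv), 2,6-lutidine (0.3 equiv), CH2Cl2, −20 to 0 °C; short filtration, used at once
Reagents that add atoms: carbon tetrabromide, BrC(Br)(Br)Br
Why: Appel reaction: the primary benzylic hydroxyl is activated by Ph3P/CBr4 and displaced by bromide under near-neutral conditions at low temperature, which a remote epoxide tolerates; the stereocentre is not involved.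

Step 9
Reactants: 6 methyl 5-oxo-4-[(triisopropylsilyl)oxy]-3-{4-[(triisopropylsilyl)oxy]phenyl}-2,5-dihydrofuran-2-carboxylate; 13 {4-(bromomethyl)-2-{[(2R)-3,3-dimethyloxiran-2-yl]methyl}phenoxy}tri(propan-2-yl)silane
Product: 15 methyl (2R)-2-[(3-{[(2R)-3,3-dimethyloxiran-2-yl]methyl}-4-[(triisopropylsilyl)oxy]phenyl)methyl]-5-oxo-4-[(triisopropylsilyl)oxy]-3-{4-[(triisopropylsilyl)oxy]phenyl}-2,5-dihydrofuran-2-carboxylate, via caesium furanolate 14 (not isolated)
Conditions: 13 (1.15 equiv), 3,4,5-trifluorophenyl-NAS bromide (C2-symmetric N-spiro binaphthyl ammonium bromide, 3 mol %; enantiomer chosen to give the R quaternary centre), Cs2CO3 (solid, 1.5 equiv), toluene, −20 °C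
Reagents that add atoms: none
Why: Solid Cs2CO3 removes the C2–H of 6, which is α to the methyl ester and vinylogously α to the lactone carbonyl, and the chiral ammonium cation carries the resulting flat 6π 2-oxidofuran 14 into toluene as a tight ion pair that attacks the activated 4-siloxybenzyl bromide 13 in an SN2 reaction. The closest known reaction type is the asymmetric phase-transfer C-alkylation of cyclic, ester-stabilised tertiary carbanions (β-keto esters, oxazoline-4-carboxylates, 3-aryl benzofuranones) to quaternary centres. No ring is closed. The new quaternary centre C2 is controlled by the catalyst: its binaphthyl and trifluorophenyl walls cover one enantiotopic face of the anion, so with the chosen enantiomer the bromide must approach the Si face of C2, which gives (2R), while the remote (R)-epoxide of 13 is a spectator. The step needs alkylation at C2 and not at C4 or oxygen; this should be secured by the bulky OTIPS group on C4, by the soft benzylic bromide in a non-polar medium, and by the fact that only attack at C2 keeps C3=C4 conjugated with the lactone carbonyl and the aryl ring. Epoxide, methyl ester, lactone and silyl ethers should be inert to carbonate in toluene at −20 °C.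

Step 10
Reactants: 15 methyl (2R)-2-[(3-{[(2R)-3,3-dimethyloxiran-2-yl]methyl}-4-[(triisopropylsilyl)oxy]phenyl)methyl]-5-oxo-4-[(triisopropylsilyl)oxy]-3-{4-[(triisopropylsilyl)oxy]phenyl}-2,5-dihydrofuran-2-carboxylate
Product: 16 methyl (2R)-2-[(3-{[(2R)-3,3-dimethyloxiran-2-yl]methyl}-4-hydroxyphenyl)methyl]-4-hydroxy-3-(4-hydroxyphenyl)-5-oxo-2,5-dihydrofuran-2-carboxylate (CNP0331593.1)
Conditions: TBAF (3.3 equiv), AcOH (3.6 equiv), THF, 0 °C to rt; pH 7 phosphate work-up
Reagents that add atoms: none
Why: Fluoride-mediated desilylation cleaves the two aryl and the one enol Si–O bond; the acetic acid buffer keeps the freed phenol ortho to the side chain protonated so that it should not open the oxirane, and neither stereocentre is touched.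

**Compound list**

1 | 4-hydroxyphenylpyruvic acid | O=C(O)C(=O)Cc1ccc(O)cc1 | starting material
2 | methyl 3-(4-hydroxyphenyl)-2-oxopropanoate | COC(=O)C(=O)Cc1ccc(O)cc1 | intermediate
3 | methyl glyoxylate | COC(=O)C=O | starting material
4 | dimethyl 2-hydroxy-3-(4-hydroxyphenyl)-4-oxopentanedioate (aldol adduct, stereoisomer mixture, not isolated) | COC(=O)C(O)C(c1ccc(O)cc1)C(=O)C(=O)OC | intermediate
5 | methyl 4-hydroxy-3-(4-hydroxyphenyl)-5-oxo-2,5-dihydrofuran-2-carboxylate (racemic) | COC(=O)C1OC(=O)C(O)=C1c1ccc(O)cc1 | intermediate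
6 | methyl 5-oxo-4-[(triisopropylsilyl)oxy]-3-{4-[(triisopropylsilyl)oxy]phenyl}-2,5-dihydrofuran-2-carboxylate (racemic) | COC(=O)C1OC(=O)C(O[Si](C(C)C)(C(C)C)C(C)C)=C1c1ccc(O[Si](C(C)C)(C(C)C)C(C)C)cc1 | intermediate
7 | 3-bromo-4-hydroxybenzaldehyde | O=Cc1ccc(O)c(Br)c1 | starting material
8 | 3-bromo-4-[(triisopropylsilyl)oxy]benzaldehyde | O=Cc1ccc(O[Si](C(C)C)(C(C)C)C(C)C)c(Br)c1 | intermediate
9 | tributyl(3-methylbut-2-en-1-yl)stannane | CCCC[Sn](CCCC)(CCCC)CC=C(C)C | starting material
10 | 3-(3-methylbut-2-en-1-yl)-4-[(triisopropylsilyl)oxy]benzaldehyde | O=Cc1ccc(O[Si](C(C)C)(C(C)C)C(C)C)c(CC=C(C)C)c1 | intermediate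
11 | {3-(3-methylbut-2-en-1-yl)-4-[(triisopropylsilyl)oxy]phenyl}methanol | OCc1ccc(O[Si](C(C)C)(C(C)C)C(C)C)c(CC=C(C)C)c1 | intermediate
12 | (3-{[(2R)-3,3-dimethyloxiran-2-yl]methyl}-4-[(triisopropylsilyl)oxy]phenyl)methanol | OCc1ccc(O[Si](C(C)C)(C(C)C)C(C)C)c(C[C@H]2OC2(C)C)c1 | intermediate
13 | {4-(bromomethyl)-2-{[(2R)-3,3-dimethyloxiran-2-yl]methyl}phenoxy}tri(propan-2-yl)silane | BrCc1ccc(O[Si](C(C)C)(C(C)C)C(C)C)c(C[C@H]2OC2(C)C)c1 | intermediate
14 | caesium 5-(methoxycarbonyl)-3-[(triisopropylsilyl)oxy]-4-{4-[(triisopropylsilyl)oxy]phenyl}furan-2-olate (not isolated; reacts as its chiral ammonium ion pair) | COC(=O)c1oc([O-])c(O[Si](C(C)C)(C(C)C)C(C)C)c1-c1ccc(O[Si](C(C)C)(C(C)C)C(C)C)cc1.[Cs+] | intermediate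
15 | methyl (2R)-2-[(3-{[(2R)-3,3-dimethyloxiran-2-yl]methyl}-4-[(triisopropylsilyl)oxy]phenyl)methyl]-5-oxo-4-[(triisopropylsilyl)oxy]-3-{4-[(triisopropylsilyl)oxy]phenyl}-2,5-dihydrofuran-2-carboxylate | COC(=O)[C@]1(Cc2ccc(O[Si](C(C)C)(C(C)C)C(C)C)c(C[C@H]3OC3(C)C)c2)OC(=O)C(O[Si](C(C)C)(C(C)C)C(C)C)=C1c1ccc(O[Si](C(C)C)(C(C)C)C(C)C)cc1 | intermediate
16 | methyl (2R)-2-[(3-{[(2R)-3,3-dimethyloxiran-2-yl]methyl}-4-hydroxyphenyl)methyl]-4-hydroxy-3-(4-hydroxyphenyl)-5-oxo-2,5-dihydrofuran-2-carboxylate | COC(=O)[C@]1(Cc2ccc(O)c(C[C@H]3OC3(C)C)c2)OC(=O)C(O)=C1c1ccc(O)cc1 | target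

**Step count and risks**

Total steps: 10 (steps 1–3 for the furanone half, steps 4–8 for the benzyl half, steps 9–10 after union).
Longest linear sequence: 7 steps (steps 4 to 10, from 3-bromo-4-hydroxybenzaldehyde).

Steps most likely to fail:

1. Step 9. The catalyst may not discriminate the two faces of the flat 2-oxidofuran well enough, or part of the alkylation may drift to C4 or oxygen. Fallback: give up catalyst control and use the epoxide stereocentre as a handle for separation. Setting out from 6 and 13, alkylation with an achiral ammonium salt (Bu4NBr, Cs2CO3, toluene, 0 °C) through the same furanolate 14 should give 15 together with its C2 epimer, methyl (2S)-2-[(3-{[(2R)-3,3-dimethyloxiran-2-yl]methyl}-4-[(triisopropylsilyl)oxy]phenyl)methyl]-5-oxo-4-[(triisopropylsilyl)oxy]-3-{4-[(triisopropylsilyl)oxy]phenyl}-2,5-dihydrofuran-2-carboxylate F1. The two are diastereomers and would be separated by preparative HPLC (silica or a polysaccharide phase); the (2R) isomer rejoins the route at 15.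

2. Step 8. Adventitious HBr or the phosphonium bromide may open the trisubstituted epoxide, or the electron-rich benzylic bromide may ionise during isolation. Fallback: brominate before the epoxide exists and epoxidise after the union. Setting out from 11, the same Appel conditions should give {4-(bromomethyl)-2-(3-methylbut-2-en-1-yl)phenoxy}tri(propan-2-yl)silane F2. Alkylation of 6 with F2 under the chiral phase-transfer conditions of step 9 should give methyl (2R)-2-{[3-(3-methylbut-2-en-1-yl)-4-[(triisopropylsilyl)oxy]phenyl]methyl}-5-oxo-4-[(triisopropylsilyl)oxy]-3-{4-[(triisopropylsilyl)oxy]phenyl}-2,5-dihydrofuran-2-carboxylate F3. Shi epoxidation of F3 (conditions of step 7) should then oxidise only the unhindered prenyl alkene, since the ring C=C is tetrasubstituted, shielded and conjugated to the lactone, and the route is rejoined at 15.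

3. Step 5. Allylic transposition on palladium may deliver the reverse-prenyl (1,1-dimethylallyl) isomer, or oxidative addition next to the bulky siloxy group may be sluggish. Fallback: build the prenyl group by metathesis instead of transferring it intact. Setting out from 8, Stille coupling with allyltributylstannane (Pd(PPh3)4, DMF, 90 °C), where both allyl termini are identical, should give 3-(prop-2-en-1-yl)-4-[(triisopropylsilyl)oxy]benzaldehyde F4. Cross-metathesis of F4 with excess 2-methylbut-2-ene (Grubbs II catalyst, CH2Cl2, 40 °C) should convert allyl into prenyl and rejoin the route at 10.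

**Further compounds**

F1 | step 9 | methyl (2S)-2-[(3-{[(2R)-3,3-dimethyloxiran-2-yl]methyl}-4-[(triisopropylsilyl)oxy]phenyl)methyl]-5-oxo-4-[(triisopropylsilyl)oxy]-3-{4-[(triisopropylsilyl)oxy]phenyl}-2,5-dihydrofuran-2-carboxylate | COC(=O)[C@@]1(Cc2ccc(O[Si](C(C)C)(C(C)C)C(C)C)c(C[C@H]3OC3(C)C)c2)OC(=O)C(O[Si](C(C)C)(C(C)C)C(C)C)=C1c1ccc(O[Si](C(C)C)(C(C)C)C(C)C)cc1
F2 | step 8 | {4-(bromomethyl)-2-(3-methylbut-2-en-1-yl)phenoxy}tri(propan-2-yl)silane | BrCc1ccc(O[Si](C(C)C)(C(C)C)C(C)C)c(CC=C(C)C)c1
F3 | step 8 | methyl (2R)-2-{[3-(3-methylbut-2-en-1-yl)-4-[(triisopropylsilyl)oxy]phenyl]methyl}-5-oxo-4-[(triisopropylsilyl)oxy]-3-{4-[(triisopropylsilyl)oxy]phenyl}-2,5-dihydrofuran-2-carboxylate | COC(=O)[C@]1(Cc2ccc(O[Si](C(C)C)(C(C)C)C(C)C)c(CC=C(C)C)c2)OC(=O)C(O[Si](C(C)C)(C(C)C)C(C)C)=C1c1ccc(O[Si](C(C)C)(C(C)C)C(C)C)cc1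
F4 | step 5 | 3-(prop-2-en-1-yl)-4-[(triisopropylsilyl)oxy]benzaldehyde | C=CCc1cc(C=O)ccc1O[Si](C(C)C)(C(C)C)C(C)C
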